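The route rests on closing ring B last through the C8–C9 bond. A tributylstannyl radical adds to the terminal alkyne (C17) of a seco-labdane 1,7-enyne; the C8 vinyl radical attacks C9 of the C9=C11 alkene (6-exo-trig), so one operation builds ring B, the exocyclic C8=C17 methylene and the C9 stereocentre. The step exploits the 1-methylene-2-alkylcyclohexane motif C17=C8–C9(H)–C11 of ring B. The precursor is an all-cis 1,2,3-trisubstituted ring A excised from dehydroabietic acid: because C4 and C10 are pseudo-symmetric, its carboxyl carbon becomes C9 while its two ring-fusion arene carbons become the C4 ester carbon and C8. Sharpless epoxidation then sets C13.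

Key step: step 12

Remark: labdane numbering is used for the target and all seco intermediates (ring A = C1–C5 and C10, ring B = C5–C10, C17 = exocyclic methylene carbon, side chain C11–C16). The target is read as the (4S,5S,9R,10S,13R) ent-labdane with the C4 ester equatorial. Compounds 1 and 8 are taken as catalogue chemicals.

Step 1
Reactants: 1 (+)-dehydroabietic acid
Product: 2 dehydroabietinol
Conditions: LiAlH4, THF, 0 °C → reflux
Reagents that add atoms: none
Why: Hydride reduction of the carboxylic acid (LiAlH4 reduction) gives the neopentyl primary alcohol; this carbon is the future C9 and no stereocentre is touched.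

Step 2
Reactants: 2 dehydroabietinol
Product: 3 dehydroabietinyl acetate
Conditions: Ac2O, pyridine, DMAP (cat.), CH2Cl2, rt
Reagents that add atoms: acetic anhydride CC(=O)OC(C)=O
Why: DMAP-catalysed O-acylation masks the carbinol as an acetate that survives RuO4, so this carbon stays at a lower oxidation level than the two carboxyls made next and the pseudo-symmetric ring A cannot become a meso triacid.

Step 3
Reactants: 3 dehydroabietinyl acetate
Product: 4 seco diacid
Conditions: RuCl3 hydrate (cat.), NaIO4, CCl4/MeCN/H2O, rt
Reagents that add atoms: sodium periodate [Na+].[O-]I(=O)(=O)=O; water O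
Why: RuO4 generated in situ degrades the electron-rich trialkylbenzene ring to carboxylic acids (oxidative arene degradation), leaving the two ring-fusion arene carbons as the C4 carboxyl and as the C8 carboxyl of a propanoic acid chain on C5, with C4, C5 and C10 untouched.

Step 4
Reactants: 4 seco diacid
Product: 5 dimethyl ester acetate
Conditions: MeI, K2CO3, DMF, rt
Reagents that add atoms: iodomethane CI
Why: SN2 O-methylation of both carboxylates esterifies even the hindered tertiary acid, which Fischer esterification would leave behind.

Step 5
Reactants: 5 dimethyl ester acetate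
Product: 6 hydroxy diester
Conditions: HCl (cat., from AcCl), MeOH, 0 °C → rt
Reagents that add atoms: none
Why: Acid-catalysed transesterification (methanolysis) removes the unhindered acetate while the α-quaternary C4 ester is inert and the chain methyl ester is unchanged; the alcohol is oxidised directly to forestall δ-lactonisation onto the cis C4 ester.

Step 6
Reactants: 6 hydroxy diester
Product: 7 aldehyde diester
Conditions: Dess–Martin periodinane, CH2Cl2, 0 °C → rt
Reagents that add atoms: none
Why: Dess–Martin oxidation converts the neopentyl primary alcohol into the non-enolisable C9 aldehyde under neutral conditions.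

Step 7
Reactants: 8 2-methylenepropane-1,3-diol
Product: 9 mono-TBS ether
Conditions: NaH (1 equiv), TBSCl (1 equiv), THF, 0 °C → rt
Reagents that add atoms: tert-butyldimethylsilyl chloride CC(C)(C)[Si](C)(C)Cl
Why: Monosilylation of the symmetrical diol through its monosodium alkoxide (O-silylation), the two hydroxyls being equivalent.

Step 8
Reactants: 9 mono-TBS ether
Product: 10 allylic bromide
Conditions: CBr4, PPh3, CH2Cl2, 0 °C
Reagents that add atoms: tetrabromomethane BrC(Br)(Br)Br
Why: Appel bromination of the primary allylic alcohol proceeds under neutral conditions that the silyl ether tolerates.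

Step 9
Reactants: 10 allylic bromide
Product: 11 homoallylic phosphonium bromide
Conditions: Ph3PCH3Br, n-BuLi, THF, −78 → 0 °C; then 10, −78 °C → rt
Reagents that add atoms: methyltriphenylphosphonium bromide C[P+](c1ccccc1)(c1ccccc1)c1ccccc1.[Br-]
Why: C-alkylation of methylenetriphenylphosphorane by the allylic bromide (ylide alkylation) adds C11 and delivers the homologous phosphonium salt.

Step 10
Reactants: 7 aldehyde diester; 11 homoallylic phosphonium bromide
Product: 13 (Z)-alkene diester, via phosphorus ylide 12 (not isolated)
Conditions: NaN(SiMe3)2, THF, −78 → 0 °C; then 7, −78 °C → rt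
Reagents that add atoms: none
Why: Wittig olefination of the hindered but non-enolisable aldehyde with the non-stabilised ylide joins the fragments at C9=C11; the (Z)-geometry follows from kinetic oxaphosphetane formation and is erased in step 12.

Step 11
Reactants: 13 (Z)-alkene diester
Product: 15 seco-labdane 1,7-enyne, via chain aldehyde 14 (not isolated)
Conditions: i-Bu2AlH, CH2Cl2, −78 °C; then MeOH, K2CO3, dimethyl (1-diazo-2-oxopropyl)phosphonate, −78 °C → rt
Reagents that add atoms: dimethyl (1-diazo-2-oxopropyl)phosphonate CC(=O)C(=[N+]=[N-])P(=O)(OC)OC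
Why: i-Bu2AlH half-reduces only the unhindered chain ester at −78 °C (the α-quaternary C4 ester is inert), and the aldehyde is homologated in the same flask to the terminal alkyne by the Ohira–Bestmann (Seyferth–Gilbert) reaction, which supplies C17.

Step 12
Reactants: 15 seco-labdane 1,7-enyne
Product: 16 C17-stannylated decalin silyl ether
Conditions: Bu3SnH (slow addition), AIBN (cat.), PhH (high dilution), 80 °C
Reagents that add atoms: tributyltin hydride CCCC[SnH](CCCC)CCCC
Why: Bu3Sn• adds reversibly to the terminal alkyne carbon C17; the C8 vinyl radical so formed adds to C9 of the C9=C11 alkene and the secondary C11 radical takes hydrogen from Bu3SnH, which carries the chain. The closest known reaction type is the tin-hydride-mediated radical cyclization of enynes through β-stannylvinyl radicals. Ring B is closed in the 6-exo-trig mode. The new stereocentre C9 is controlled by ring A: C5 and C10 hold the two reacting chains equatorial and gauche, and in the chair-like transition state C11 lies pseudo-equatorial, so H-9 should end axial on the face of H-5 and anti to the C10 methyl (trans-decalin, equatorial side chain). The step needs ring closure to outrun hydrogen transfer to the vinyl radical and 6-exo attack at C9 to beat 7-endo attack at C11; slow addition at high dilution, the pre-organisation by ring A and the lack of any hydrogen on C4 or C10 for 1,5-transfer should secure this. The C17–Sn bond (E/Z isomers expected, of no consequence) is a traceless handle removed in step 13.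

Step 13
Reactants: 16 C17-stannylated decalin silyl ether
Product: 17 allylic alcohol
Conditions: HCl (1 M aq.), THF/MeOH, 0 °C → rt
Reagents that add atoms: none
Why: Ipso-protodestannylation of the vinylstannane (protonation at C17, loss of tin from the β-stannyl cation) and acid cleavage of the primary silyl ether proceed together under dilute acid that should not isomerise the 1,1-disubstituted alkenes.

Step 14
Reactants: 17 allylic alcohol
Product: 18 (13S)-epoxy alcohol
Conditions: Ti(OiPr)4 (cat.), L-(+)-diethyl tartrate (cat.), t-BuOOH, 4 Å MS, CH2Cl2, −20 °C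
Reagents that add atoms: tert-butyl hydroperoxide CC(C)(C)OO
Why: Sharpless asymmetric epoxidation acts only on the allylic-alcohol alkene (the C8=C17 alkene has no directing hydroxyl), and L-(+)-diethyl tartrate should deliver oxygen to the face giving the (13S)-epoxide by reagent control, as for other 2-substituted allylic alcohols.

Step 15
Reactants: 18 (13S)-epoxy alcohol
Product: 19 target diol
Conditions: Me3SI, n-BuLi, THF, −10 °C → rt
Reagents that add atoms: trimethylsulfonium iodide C[S+](C)C.[I-]
Why: Dimethylsulfonium methylide opens the terminal epoxide at its CH2 carbon (C14) and the resulting sulfonium alkoxide loses Me2S by ylide-mediated elimination (one-carbon epoxide-to-allylic-alcohol homologation), creating the C14=C15 vinyl group without touching C13, whose descriptor becomes R by priority change only.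

Compound list

1 | (+)-dehydroabietic acid, (1R,4aS,10aR)-1,4a-dimethyl-7-(propan-2-yl)-1,2,3,4,4a,9,10,10a-octahydrophenanthrene-1-carboxylic acid | CC(C)c1ccc2c(c1)CC[C@H]3[C@@](C(=O)O)(C)CCC[C@]23C | starting material
2 | dehydroabietinol (carboxyl of 1 reduced to CH2OH) | CC(C)c1ccc2c(c1)CC[C@H]3[C@@](CO)(C)CCC[C@]23C | intermediate
3 | dehydroabietinyl acetate | CC(C)c1ccc2c(c1)CC[C@H]3[C@@](COC(C)=O)(C)CCC[C@]23C | intermediate
4 | seco diacid: cyclohexane ring A with C4 (CH3, CO2H), C5 (H, CH2CH2CO2H) and C10 (CH3, CH2OAc); both ring methyls and the C5 chain cis, CO2H and CH2OAc on the opposite face | OC(=O)CC[C@H]1[C@@](COC(C)=O)(C)CCC[C@]1(C)C(=O)O | intermediate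
5 | dimethyl ester acetate (both acids of 4 as methyl esters) | COC(=O)CC[C@H]1[C@@](COC(C)=O)(C)CCC[C@]1(C)C(=O)OC | intermediate
6 | hydroxy diester (C9 primary alcohol) | COC(=O)CC[C@H]1[C@@](CO)(C)CCC[C@]1(C)C(=O)OC | intermediate
7 | aldehyde diester (C9 aldehyde on C10) | COC(=O)CC[C@H]1[C@@](C=O)(C)CCC[C@]1(C)C(=O)OC | intermediate
8 | 2-methylenepropane-1,3-diol | C=C(CO)CO | starting material
9 | 2-[(tert-butyldimethylsilyloxy)methyl]prop-2-en-1-ol | C=C(CO)CO[Si](C)(C)C(C)(C)C | intermediate
10 | [2-(bromomethyl)prop-2-enyloxy](tert-butyl)dimethylsilane | C=C(CBr)CO[Si](C)(C)C(C)(C)C | intermediate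
11 | {3-[(tert-butyldimethylsilyloxy)methyl]but-3-en-1-yl}triphenylphosphonium bromide | C=C(CC[P+](c1ccccc1)(c1ccccc1)c1ccccc1)CO[Si](C)(C)C(C)(C)C.[Br-] | intermediate
12 | phosphorus ylide of 11 | C=C(CC=P(c1ccccc1)(c1ccccc1)c1ccccc1)CO[Si](C)(C)C(C)(C)C | intermediate
13 | (Z)-alkene diester: C10 bears (Z)-CH=CH–CH2–C(=CH2)–CH2OTBS, C5 bears CH2CH2CO2Me, C4 bears CH3 and CO2Me | COC(=O)CC[C@H]1[C@@](/C=C\CC(=C)CO[Si](C)(C)C(C)(C)C)(C)CCC[C@]1(C)C(=O)OC | intermediate
14 | chain aldehyde (C8 aldehyde of 13) | O=CCC[C@H]1[C@@](/C=C\CC(=C)CO[Si](C)(C)C(C)(C)C)(C)CCC[C@]1(C)C(=O)OC | intermediate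
15 | seco-labdane 1,7-enyne: C5 bears CH2CH2C≡CH (C8≡C17), C10 bears the (Z)-C9=C11 side chain | C#CCC[C@H]1[C@@](/C=C\CC(=C)CO[Si](C)(C)C(C)(C)C)(C)CCC[C@]1(C)C(=O)OC | intermediate
16 | C17-stannylated decalin silyl ether: trans-decalin, C8=C17H–SnBu3 (E/Z), C9 side chain CH2CH2C(=CH2)CH2OTBS equatorial | C=C(CO[Si](C)(C)C(C)(C)C)CC[C@@H]1C(=C[Sn](CCCC)(CCCC)CCCC)CC[C@H]2[C@@]1(C)CCC[C@]2(C)C(=O)OC | intermediate
17 | allylic alcohol: decalin with exocyclic C8=C17 and side chain CH2CH2C(=CH2)CH2OH | C=C(CO)CC[C@@H]1C(=C)CC[C@H]2[C@@]1(C)CCC[C@]2(C)C(=O)OC | intermediate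
18 | (13S)-13,14-epoxy-16-ol | O1C[C@@]1(CO)CC[C@@H]2C(=C)CC[C@H]3[C@@]2(C)CCC[C@]3(C)C(=O)OC | intermediate
19 | target, methyl (4S,5S,9R,10S,13R)-13,16-dihydroxylabda-8(17),14-dien-oate with the C4 ester equatorial (ent-labdane) | C=C[C@@](O)(CO)CC[C@@H]1C(=C)CC[C@H]2[C@@]1(C)CCC[C@]2(C)C(=O)OC | target

Total step count: 15. Longest linear sequence: 12 steps (1 to 19 through steps 1–6 and 10–15); steps 7–9 make the phosphonium salt.

Steps most likely to fail

Step 12. The risk is hydrogen transfer to the β-stannylvinyl radical before ring closure (plain hydrostannation), attack at C11 instead of the neopentyl-flanked C9, or homoallyl rearrangement of the C11 radical. The fallback sets out from 15. Markovnikov bromoboration–protonolysis (B-bromo-9-borabicyclo[3.3.1]nonane, CH2Cl2, 0 °C; then AcOH) would give the 2-bromo-1-alkene F1. Bromine abstraction with (Me3Si)3SiH and Et3B/air in toluene at room temperature generates the C8 vinyl radical irreversibly, with no hydrometalation channel and under a slower hydrogen donor at lower temperature, and should close ring B to the tin-free decalin silyl ether F2. Bu4NF in THF then removes the silyl group and the route is rejoined at 17.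

Step 3. The risk is benzylic oxidation at C7 (which deactivates the ring), C–H hydroxylation, or stalling at partly degraded keto acids. The fallback sets out from 3 and leaves oxo-ruthenium chemistry: exhaustive ozonolysis of the arene (O3, AcOH/CH2Cl2, then H2O2/HCO2H work-up) should converge on the same diacid 4, where the route is rejoined. No new isolated compound arises.

Step 15. The risk is slow opening at the neopentyl-type epoxide CH2, or stalling of the elimination at the sulfonium stage. The fallback sets out from 17 and takes the vinyl group from C16 instead. Sharpless epoxidation with D-(−)-diethyl tartrate would give the (13R)-epoxy alcohol F3; Dess–Martin oxidation would give the epoxy aldehyde F4; Ph3P=CH2 in THF would methylenate it to the vinyl epoxide F5. Hydroxide (NaOH, H2O/DMSO, 60 °C) should then open the epoxide at its CH2 terminus with C13 untouched, arriving at 19. The roles of C14 and C16 are exchanged, hence the enantiomeric tartrate.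

Further compounds
F1 | step 12 | 2-bromo-1-alkene (C8 bromide in place of the alkyne of 15) | C=C(Br)CC[C@H]1[C@@](/C=C\CC(=C)CO[Si](C)(C)C(C)(C)C)(C)CCC[C@]1(C)C(=O)OC
F2 | step 12 | tin-free decalin silyl ether (TBS ether of 17) | C=C(CO[Si](C)(C)C(C)(C)C)CC[C@@H]1C(=C)CC[C@H]2[C@@]1(C)CCC[C@]2(C)C(=O)OC
F0 | step 3 | none | none
F3 | step 15 | (13R)-epoxy alcohol (C13 epimer of 18) | O1C[C@]1(CO)CC[C@@H]2C(=C)CC[C@H]3[C@@]2(C)CCC[C@]3(C)C(=O)OC
F4 | step 15 | epoxy aldehyde (C16 aldehyde) | O1C[C@]1(C=O)CC[C@@H]2C(=C)CC[C@H]3[C@@]2(C)CCC[C@]3(C)C(=O)OC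
F5 | step 15 | vinyl epoxide (13,14-epoxide with C13 vinyl) | O1C[C@]1(C=C)CC[C@@H]2C(=C)CC[C@H]3[C@@]2(C)CCC[C@]3(C)C(=O)OC
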